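The vessel on the table was a stirred, isothermal flask of substrate and free catalyst, fed with partner in portions, and the chair opened with the two earlier runs and the question.

common to all: substrate 20 mM
- Saturday's: partner 36 mM (in portions, 2); free catalyst 13 µM; run made earlier; portions every 2.5 h
- Tuesday's: partner 36 mM (in portions, 2); free catalyst 30 µM; run made earlier; portions every 2.5 h
- flask: partner 36.0 mM (in portions, 2); free catalyst 20 µM; the portions of partner follow each other after 2.5 h, the first at the start; time 10 h

| run | time / h | substrate / % | product / % |
|---|---|---|---|
| Saturday's | 0.667 | 96 | 0 |
| Saturday's | 1.33 | 94 | 6 |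
| Saturday's | 2.50 | 96 | 4 |
| Saturday's | 4.00 | 91 | 11 |
| Saturday's | 8.00 | 80 | 18 |
| Tuesday's | 0.667 | 98 | 4 |
| Tuesday's | 1.33 | 92 | 5 |
| Tuesday's | 2.50 | 90 | 12 |
| Tuesday's | 4.00 | 80 | 19 |
| Tuesday's | 8.00 | 61 | 37 |

(standard deviation of a reading: 1.5 percentage points)

1. concentration of substrate at 10 h, in mM
2. concentration of product at 10 h, in mM

- steps that have been proposed: partner + free catalyst -> catalyst intermediate A; 2 catalyst intermediate A <-> resting dimer; catalyst intermediate A -> by-product + catalyst intermediate B; catalyst intermediate C <-> free catalyst + product; substrate + catalyst intermediate B -> catalyst intermediate C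

The analyst argued that c(substrate) stands in millimolar and c(free catalyst) in micromolar, so each catalyst must go round many times, and counting those rounds was the cheapest way to the answer. Saturday's run reached 18% product at 8.00 h, which she counted as 277 turnovers. Tuesday's reached 37%, or 247. Were these different? She thought not: Tuesday's count on Saturday's catalyst gives 16.0% product against the 18% read, a gap comparable to the scatter of 1.5 percentage points.

Their mean over the time, 32.7 /h, she called the turnover rate (the turnover frequency), product made per catalyst charged per hour. Held flat on this flask's 20 µM for 10 h, it gave her 6.54 mM product and 13.5 mM substrate. That product figure stays below the 20 mM of substrate charged, so she applied no cap.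

The forecaster, arguing from rates, put substrate at 13.4 mM, in a range of 12.4 mM to 14.4 mM, and product at 6.6 mM, in a range of 5.6 mM to 7.6 mM, and read the runs as “near zero order in substrate”. The analyst's product figure lay slightly lower, inside that range.

The flask gave 13.3 mM substrate and 6.66 mM product.

    partner + free catalyst → catalyst intermediate A (k = 1.10 /M/s)
    2 catalyst intermediate A ⇌ resting dimer (K = 17000 /M, k = 1.00 /M/s)
    catalyst intermediate A → by-product + catalyst intermediate B (k = 0.0350 /s)
    catalyst intermediate C ⇌ free catalyst + product (K = 0.0120 M, k = 0.140 /s)
    substrate + catalyst intermediate B → catalyst intermediate C (k = 2.30 /M/s)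

The product of this flask, per catalyst charged and per hour, comes to 33.3 /h, beside the 32.7 /h carried from the runs. One more flask, like this one but charged with 0.080 mM of free catalyst, takes the same reckoning: 32.7 /h on that catalyst over 10 h gives 26.2 mM product, more than the 20 mM of substrate charged, so the flat count has to be capped at the charge. Its own count came to 21.4 /h, lower than the carried rate. That flask ended with 17.1 mM product and 2.90 mM substrate.

The runs were computed with made-up constants; the scatter is artificial.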